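Benzyl docosanoate is cut at the C2–C3 bond. C1, C2 and the benzyloxy oxygen form an acetate unit that comes from a malonate half-ester, and C3–C22 is the even-numbered chain of icosanoic acid. The only ring, the phenyl of the benzyl group, is a spectator. In one operation the magnesium enolate of monobenzyl malonate is C-acylated by the icosanoyl imidazolide and sheds carbon dioxide, which joins C2 to C3 and brings the benzyl ester in ready-made. The precursor is the N-acylimidazole of the C20 acid, made with carbonyldiimidazole. The C3 ketone is then removed by reduction, dehydration and conjugate reduction, all of which spare the benzyl ester.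

Key step: step 2

Remark on the chemistry: the target has no stereocenter. The C3 carbinol centre of compounds 8 and 9 is assumed to form as the racemate and is erased in step 4, so no stereocontrol is planned.

Step 1
Reactants: 1 icosanoic acid; 2 1,1'-carbonyldiimidazole
Product: 3 1-(imidazol-1-yl)icosan-1-one
Conditions: CDI (1.0 equiv), THF, 40 °C until gas evolution stops; concentrate, crude solid (containing the liberated imidazole) used as such
Reagents that add atoms: 1,1'-carbonyldiimidazole (compound 2), O=C(n1ccnc1)n1ccnc1
Why: Carboxyl activation by acyl transfer: the acid adds to carbonyldiimidazole, and the mixed anhydride collapses with loss of carbon dioxide and imidazole to the N-acylimidazole, a reaction that needs no added base and meets no other functional group in the saturated chain.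

Step 2
Reactants: 3 1-(imidazol-1-yl)icosan-1-one; 4 monobenzyl malonate
Product: 7 benzyl 3-oxodocosanoate, via magnesium enolate of monobenzyl malonate 5 (not isolated), via magnesium C-acylmalonate chelate 6 (not isolated)
Conditions: 4 (1.5 equiv), anhydrous MgCl2 (1.5 equiv), Et3N (3 equiv), THF/MeCN, rt; then 3 in THF, rt to 40 °C; cold 1 M HCl work-up
Reagents that add atoms: none
Why: Triethylamine and MgCl2 convert the half-ester into the chelated magnesium enolate–carboxylate 5, whose central carbon attacks the acyl imidazolide, expels imidazole and forms the C2–C3 bond. The acylmalonate chelate 6 then loses carbon dioxide, at the latest on acidification, which makes the condensation irreversible and leaves the beta-keto ester. The closest known reaction type is the decarboxylative Claisen condensation of magnesium malonate half-esters with acyl imidazolides (Masamune–Brooks type). No ring is closed and no stereocenter is formed. The step needs C- over O-acylation and mono- over double acylation: the six-membered magnesium chelate ties up both oxygens so that carbon is the nucleophile, and the acylated product stays as an unreactive chelate until work-up. The imidazolide is a mild acyl donor that does not form a ketene under these conditions, and the benzyl ester arrives untouched with the malonate unit.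

Step 3
Reactants: 7 benzyl 3-oxodocosanoate
Product: 8 benzyl 3-hydroxydocosanoate (racemic)
Conditions: NaBH4 (0.5 equiv), THF/EtOH, −10 to 0 °C; aq NH4Cl
Reagents that add atoms: none
Why: Chemoselective sodium borohydride reduction of a ketone next to an ester, which at low temperature with a limited charge of hydride leaves the benzyl ester alone; the new C3 carbinol centre forms without control as the racemate, which is harmless because step 4 removes it.

Step 4
Reactants: 8 benzyl 3-hydroxydocosanoate
Product: 10 benzyl (E)-docos-2-enoate, via benzyl 3-(methylsulfonyloxy)docosanoate 9 (not isolated)
Conditions: MsCl, Et3N, CH2Cl2, 0 °C; then DBU, 0 °C to rt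
Reagents that add atoms: none
Why: Sulfonylation of the secondary alcohol followed by base-induced E1cB elimination: the acidic C2 hydrogens next to the ester let DBU expel the C3 mesylate through the ester enolate, so the double bond ends up conjugated at C2–C3 with the E geometry favoured, and the geometry is of no consequence since the alkene is reduced next.

Step 5
Reactants: 10 benzyl (E)-docos-2-enoate
Product: 11 benzyl docosanoate
Conditions: Cu(OAc)2·H2O (cat.), 1,2-bis(diphenylphosphino)benzene (cat.), (EtO)2MeSiH, t-BuOH, toluene, rt; aq NH4F work-up
Reagents that add atoms: none
Why: Copper hydride conjugate reduction: the bisphosphine-ligated monovalent copper hydride generated from Cu(OAc)2 and the silane delivers hydride to C3 of the enoate, tert-butanol protonates the copper enolate at C2 and regenerates the catalyst, and this soft hydride attacks neither the ester carbonyl nor the benzylic C–O bond, which heterogeneous hydrogenation would cleave.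

Compound list
1 | icosanoic acid | CCCCCCCCCCCCCCCCCCCC(=O)O | starting material
2 | 1,1'-carbonyldiimidazole | O=C(n1ccnc1)n1ccnc1 | starting material
3 | 1-(imidazol-1-yl)icosan-1-one (icosanoyl imidazolide) | CCCCCCCCCCCCCCCCCCCC(=O)n1ccnc1 | intermediate
4 | monobenzyl malonate (3-(benzyloxy)-3-oxopropanoic acid) | OC(=O)CC(=O)OCc1ccccc1 | starting material
5 | magnesium enolate of monobenzyl malonate (chelated enolate–carboxylate) | [Mg+2].[O-]C(=O)/C=C(\[O-])OCc1ccccc1 | intermediate
6 | magnesium C-acylmalonate chelate (magnesium salt of 2-(benzyloxycarbonyl)-3-oxodocosanoic acid in its enolate form; enolate geometry not defined) | [Mg+2].CCCCCCCCCCCCCCCCCCCC([O-])=C(C(=O)[O-])C(=O)OCc1ccccc1 | intermediate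
7 | benzyl 3-oxodocosanoate | CCCCCCCCCCCCCCCCCCCC(=O)CC(=O)OCc1ccccc1 | intermediate
8 | benzyl 3-hydroxydocosanoate (racemic) | CCCCCCCCCCCCCCCCCCCC(O)CC(=O)OCc1ccccc1 | intermediate
9 | benzyl 3-(methylsulfonyloxy)docosanoate (racemic) | CCCCCCCCCCCCCCCCCCCC(OS(C)(=O)=O)CC(=O)OCc1ccccc1 | intermediate
10 | benzyl (E)-docos-2-enoate | CCCCCCCCCCCCCCCCCCC/C=C/C(=O)OCc1ccccc1 | intermediate
11 | benzyl docosanoate | CCCCCCCCCCCCCCCCCCCCCC(=O)OCc1ccccc1 | target

Total step count: 5
Longest linear sequence: 5 steps (from icosanoic acid 1 to target 11)

Steps most likely to fail

Step 2. The imidazolide may be hydrolysed back to the acid by adventitious water, the long-chain acyl donor may dissolve poorly in the polar medium, or acylation may stall or go partly on oxygen, so the C2–C3 bond would form incompletely. The fallback sets out from compound 1 and comes back at compound 7. Icosanoic acid would be condensed with Meldrum's acid (DCC, DMAP, CH2Cl2, 0 °C to rt) to give 5-(1-hydroxyicosylidene)-2,2-dimethyl-1,3-dioxane-4,6-dione F1. Heating this with benzyl alcohol in toluene at reflux should open the dioxanedione through the acylketene, with loss of acetone and carbon dioxide, and deliver benzyl 3-oxodocosanoate 7.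

Step 4. The mesylate may be displaced by chloride before elimination, or the base may move the double bond out of conjugation to the 3-enoate, which the copper hydride would not reduce. The fallback sets out from compound 7 and comes back at compound 10. The keto ester would be converted (NaH, THF, 0 °C, then PhNTf2) into benzyl (Z)-3-(trifluoromethylsulfonyloxy)docos-2-enoate F2. Homogeneous palladium-catalysed formate reduction of the enol triflate (Pd(OAc)2, PPh3, Bu3N, HCO2H, DMF, 60 °C) should then replace the triflate by hydrogen and give the 2-enoate 10 with the double bond fixed at C2–C3.

Step 5. Conjugate reduction of the waxy, poorly soluble enoate may stop short through catalyst deactivation, or the silyl ketene acetal formed when protonation lags may undergo condensation side reactions. The fallback sets out from compound 8 and comes back at compound 11, bypassing the alkene altogether. The hydroxy ester would be acylated with phenyl chlorothionoformate (pyridine, DMAP cat., CH2Cl2, 0 °C to rt) to give benzyl 3-(phenoxycarbonothioyloxy)docosanoate F3. Barton–McCombie radical deoxygenation (Bu3SnH, AIBN, toluene, 90 °C) should then replace the C3 oxygen by hydrogen and give benzyl docosanoate 11 without touching the benzyl ester.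

Further compounds
F1 | step 2 | 5-(1-hydroxyicosylidene)-2,2-dimethyl-1,3-dioxane-4,6-dione | CCCCCCCCCCCCCCCCCCCC(O)=C1C(=O)OC(C)(C)OC1=O
F2 | step 4 | benzyl (Z)-3-(trifluoromethylsulfonyloxy)docos-2-enoate | CCCCCCCCCCCCCCCCCCC/C(OS(=O)(=O)C(F)(F)F)=C/C(=O)OCc1ccccc1
F3 | step 5 | benzyl 3-(phenoxycarbonothioyloxy)docosanoate (racemic) | CCCCCCCCCCCCCCCCCCCC(OC(=S)Oc1ccccc1)CC(=O)OCc1ccccc1
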